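**Plan**

- Late cuts: the four benzyl ethers and the ethyl ether on apigenin O5 come off last. Before that, the pyranone of the 5,7-dihydroxychromone is opened to a 1,3-diketone (an aryl methyl ester on chroman C6 plus acetophenone 27), and apigenin ring C is opened to a chalcone.
- Central cut: apigenin ring A is split at C8a–C8 and C6–C7. This works because apigenin C8, the biaryl carbon bonded to chroman C8, sits between the oxygen-bearing carbons C7 and C8a of a 1,3,5-trioxygenated ring, which is the pattern a vinylketene and an aryl siloxyalkyne deliver.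
- Ring order forward: chroman pyran ring (steps 1–2), apigenin ring A grown on the C8 alkyne (step 6), apigenin ring C (step 11), pyranone of the second chromone (step 14). The chroman benzene ring, apigenin ring B and ring A of the second chromone are bought.
- Chain joining: the C8 alkyne comes from a Sonogashira coupling at iodine; the C6 carbon comes from carbonylation of a bromide that is carried as a spectator.
- Stereochemistry: the target has no stereocentre, so nothing needs to be controlled.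

Key step: step 6

Remark: the target SMILES carries no stereodescriptor, so the biaryl axis is treated as not configurationally defined; intermediates 13 and 23 are racemic and lose their stereocentre within the same step.

**Route**

Step 1
Reactants: 1 4-bromo-2-iodophenol; 2 prenyl bromide (1-bromo-3-methylbut-2-ene)
Product: 3 4-bromo-2-iodo-6-(3-methylbut-2-en-1-yl)phenol
Conditions: NaH, toluene, 0 °C; then 2, rt
Reagents that add atoms: none
Why: Ortho C-alkylation of a phenoxide: the tight sodium ion pair in a non-polar solvent shields oxygen, and C6 is the only open ortho position.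

Step 2
Reactants: 3 4-bromo-2-iodo-6-(3-methylbut-2-en-1-yl)phenol
Product: 4 6-bromo-8-iodo-2,2-dimethylchroman
Conditions: p-TsOH·H2O (cat.), toluene, 80 °C
Reagents that add atoms: none
Why: Acid-catalysed intramolecular hydroalkoxylation: protonation of the trisubstituted alkene gives the tertiary cation, which the phenol oxygen traps in a six-membered ring.

Step 3
Reactants: 4 6-bromo-8-iodo-2,2-dimethylchroman; 5 ethynyltrimethylsilane
Product: 6 [(6-bromo-2,2-dimethylchroman-8-yl)ethynyl]trimethylsilane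
Conditions: PdCl2(PPh3)2 (cat.), CuI (cat.), Et3N, THF, rt
Reagents that add atoms: none
Why: Sonogashira coupling: at room temperature oxidative addition into C–I is much faster than into C–Br, so the bromide should remain.

Step 4
Reactants: 6 [(6-bromo-2,2-dimethylchroman-8-yl)ethynyl]trimethylsilane
Product: 7 6-bromo-8-ethynyl-2,2-dimethylchroman
Conditions: K2CO3 (cat.), MeOH/THF, rt
Reagents that add atoms: none
Why: Base-mediated protodesilylation: methoxide cleaves the alkynyl C–Si bond and nothing else in the molecule is base-sensitive.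

Step 5
Reactants: 7 6-bromo-8-ethynyl-2,2-dimethylchroman
Product: 10 6-bromo-2,2-dimethyl-8-[(triisopropylsilyloxy)ethynyl]chroman, via lithium acetylide 8 (not isolated), via lithium ynolate 9 (not isolated)
Conditions: LiN(SiMe3)2, THF, −78 °C; LiOOC(CH3)3 (from t-BuOOH + LiN(SiMe3)2), −78 → 0 °C; TIPSOTf, −78 → 0 °C
Reagents that add atoms: lithium tert-butyl peroxide [Li+].[O-]OC(C)(C)C (made in the flask from tert-butyl hydroperoxide CC(C)(C)OO); triisopropylsilyl trifluoromethanesulfonate CC(C)[Si](OS(=O)(=O)C(F)(F)F)(C(C)C)C(C)C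
Why: Julia-type acetylide oxidation: the acetylide attacks the electrophilic peroxide oxygen to give the ynolate, the bulky silyl triflate silylates on oxygen, and the amide base (unlike an alkyllithium) leaves the C–Br bond alone.

Step 6
Reactants: 10 6-bromo-2,2-dimethyl-8-[(triisopropylsilyloxy)ethynyl]chroman; 11 3-ethoxycyclobut-2-en-1-one
Product: 16 2-(6-bromo-2,2-dimethylchroman-8-yl)-5-ethoxy-3-(triisopropylsilyloxy)phenol, via 3-ethoxyvinylketene 12 (not isolated), via vinylcyclobutenone 13 (not isolated), via dienylketene 14 (not isolated), via cyclohexadienone 15 (not isolated)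
Conditions: toluene, 100 °C, sealed tube (11 in slight excess)
Reagents that add atoms: none
Why: Heating opens 11 by 4π electrocyclic cleavage to vinylketene 12, and the aryl-bearing carbon of the polarized siloxyalkyne attacks the ketene carbonyl carbon in a (2+2) cycloaddition that forms apigenin C8a–C8 and C6–C7 and gives 13. A second 4π opening leads to dienylketene 14, whose 6π electrocyclization (re-forming C4a–C8a) gives dienone 15 and, after tautomerization, phenol 16, so ring A closes by a pericyclic mode and no coupling at a crowded arene carbon is needed. The closest known reaction type is the Danheiser benzannulation of cyclobutenones with siloxyalkynes, which gives resorcinol monosilyl ethers carrying the alkyne substituent between the two oxygens. No stereocentre is formed. The step needs regiocontrol, and the oxygen-induced polarization of the ynol ether secures it by pairing its nucleophilic carbon with the electrophilic ketene carbon, while the bromide and the chroman ether are thermal spectators. The three oxygens emerge differentiated as hydroxyl, silyl ether and ethyl ether, with the ethyl ether para to the aryl group, so only an oxygen flanking the biaryl carbon can later become the pyranone oxygen.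

Step 7
Reactants: 16 2-(6-bromo-2,2-dimethylchroman-8-yl)-5-ethoxy-3-(triisopropylsilyloxy)phenol
Product: 17 2-(6-bromo-2,2-dimethylchroman-8-yl)-5-ethoxybenzene-1,3-diol
Conditions: Bu4NF, THF, 0 °C; aq NH4Cl
Reagents that add atoms: none
Why: Fluoride desilylation of an aryl silyl ether gives a resorcinol whose two ring CH positions are equivalent, so any silyl migration during step 6 is harmless and the next acylation can give only one ketone.

Step 8
Reactants: 17 2-(6-bromo-2,2-dimethylchroman-8-yl)-5-ethoxybenzene-1,3-diol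
Product: 19 1-[3-(6-bromo-2,2-dimethylchroman-8-yl)-6-ethoxy-2,4-dihydroxyphenyl]ethan-1-one, via difluoroboron chelate 18 (not isolated)
Conditions: AcOH, BF3·OEt2, 80 °C; then aq NaOAc/MeOH, 60 °C
Reagents that add atoms: acetic acid CC(=O)O
Why: Friedel–Crafts (Nencki-type) C-acetylation of a resorcinol: either open position is ortho to one hydroxyl and para to the other, the ketone is held as its boron chelate until hydrolysis, and the less activated chroman ring should not compete.

Step 9
Reactants: 19 1-[3-(6-bromo-2,2-dimethylchroman-8-yl)-6-ethoxy-2,4-dihydroxyphenyl]ethan-1-one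
Product: 20 1-[4-(benzyloxy)-3-(6-bromo-2,2-dimethylchroman-8-yl)-6-ethoxy-2-hydroxyphenyl]ethan-1-one
Conditions: BnBr (1.05 equiv), K2CO3, acetone, reflux
Reagents that add atoms: benzyl bromide BrCc1ccccc1
Why: Williamson etherification: the 2-hydroxyl is hydrogen-bonded to the ketone and flanked on both sides, so the 4-hydroxyl should react selectively.

Step 10
Reactants: 20 1-[4-(benzyloxy)-3-(6-bromo-2,2-dimethylchroman-8-yl)-6-ethoxy-2-hydroxyphenyl]ethan-1-one; 21 4-(benzyloxy)benzaldehyde
Product: 22 (E)-1-[4-(benzyloxy)-3-(6-bromo-2,2-dimethylchroman-8-yl)-6-ethoxy-2-hydroxyphenyl]-3-[4-(benzyloxy)phenyl]prop-2-en-1-one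
Conditions: KOH, EtOH/THF, rt
Reagents that add atoms: none
Why: Claisen–Schmidt condensation: the methyl ketone enolate adds to the non-enolizable aldehyde and dehydration gives the conjugated E enone.

Step 11
Reactants: 22 (E)-1-[4-(benzyloxy)-3-(6-bromo-2,2-dimethylchroman-8-yl)-6-ethoxy-2-hydroxyphenyl]-3-[4-(benzyloxy)phenyl]prop-2-en-1-one
Product: 24 7-(benzyloxy)-2-[4-(benzyloxy)phenyl]-8-(6-bromo-2,2-dimethylchroman-8-yl)-5-ethoxy-4H-chromen-4-one, via flavanone 23 (not isolated)
Conditions: I2 (cat.), DMSO, 120 °C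
Reagents that add atoms: none
Why: Iodine/DMSO oxidative cyclization of a 2′-hydroxychalcone: oxa-Michael closure and iodine-mediated dehydrogenation (DMSO as terminal oxidant) give the flavone, and since the other ortho oxygen is the ethyl ether only the hydroxyl next to the biaryl carbon can close, which fixes the 8-aryl pattern.

Step 12
Reactants: 24 7-(benzyloxy)-2-[4-(benzyloxy)phenyl]-8-(6-bromo-2,2-dimethylchroman-8-yl)-5-ethoxy-4H-chromen-4-one
Product: 25 methyl 8-{7-(benzyloxy)-2-[4-(benzyloxy)phenyl]-5-ethoxy-4-oxo-4H-chromen-8-yl}-2,2-dimethylchroman-6-carboxylate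
Conditions: CO (1 atm), Pd(OAc)2 (cat.), Xantphos (cat.), Et3N, MeOH/toluene, 80 °C
Reagents that add atoms: carbon monoxide [C-]#[O+]; methanol CO
Why: Palladium-catalysed alkoxycarbonylation of an aryl bromide: the bromide has two ortho hydrogens, and the flavone and benzyl ethers are inert to CO, amine and methanol.

Step 13
Reactants: 26 2′,4′,6′-trihydroxyacetophenone
Product: 27 1-[2,4-bis(benzyloxy)-6-hydroxyphenyl]ethan-1-one
Conditions: BnBr (2.1 equiv), K2CO3, DMF, rt
Reagents that add atoms: benzyl bromide BrCc1ccccc1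
Why: Williamson etherification limited to two equivalents: after the first ortho hydroxyl and the para hydroxyl are benzylated, the remaining ortho hydroxyl is chelated to the ketone and should stay free.

Step 14
Reactants: 25 methyl 8-{7-(benzyloxy)-2-[4-(benzyloxy)phenyl]-5-ethoxy-4-oxo-4H-chromen-8-yl}-2,2-dimethylchroman-6-carboxylate; 27 1-[2,4-bis(benzyloxy)-6-hydroxyphenyl]ethan-1-one
Product: 29 5,7-bis(benzyloxy)-2-(8-{7-(benzyloxy)-2-[4-(benzyloxy)phenyl]-5-ethoxy-4-oxo-4H-chromen-8-yl}-2,2-dimethylchroman-6-yl)-4H-chromen-4-one, via 1,3-diketone 28 (not isolated)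
Conditions: 27, LiN(SiMe3)2 (excess), THF, −78 → −10 °C; then 25, −78 °C → rt; aq HCl; then AcOH, H2SO4 (cat.), 80 °C
Reagents that add atoms: none
Why: Crossed Claisen condensation of the phenoxide-enolate dianion of 27 with the methyl aroate (the diketone stage of a Baker–Venkataraman flavone synthesis), driven by deprotonation of the diketone, followed by acid-catalysed cyclodehydration through the free ortho hydroxyl.

Step 15
Reactants: 29 5,7-bis(benzyloxy)-2-(8-{7-(benzyloxy)-2-[4-(benzyloxy)phenyl]-5-ethoxy-4-oxo-4H-chromen-8-yl}-2,2-dimethylchroman-6-yl)-4H-chromen-4-one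
Product: 30 8-[6-(5,7-dihydroxy-4-oxo-4H-chromen-2-yl)-2,2-dimethylchroman-8-yl]-5,7-dihydroxy-2-(4-hydroxyphenyl)-4H-chromen-4-one (CNP0127025.0)
Conditions: BCl3 (excess), C6HMe5, CH2Cl2, −78 → 0 °C; MeOH, then H2O
Reagents that add atoms: none
Why: Lewis-acid ether cleavage: BCl3 removes aryl benzyl ethers at low temperature with pentamethylbenzene trapping the benzyl cations, the ethyl ether peri to the C4 carbonyl is cleaved through the boron chelate, and the chroman oxygen is shielded by its gem-dimethyl group and the C8 aryl group.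

**Compound list**

1 | 4-bromo-2-iodophenol | Oc1ccc(Br)cc1I | starting material
2 | prenyl bromide (1-bromo-3-methylbut-2-ene) | CC(C)=CCBr | starting material
3 | 4-bromo-2-iodo-6-(3-methylbut-2-en-1-yl)phenol | CC(C)=CCc1cc(Br)cc(I)c1O | intermediate
4 | 6-bromo-8-iodo-2,2-dimethylchroman | CC1(C)CCc2cc(Br)cc(I)c2O1 | intermediate
5 | ethynyltrimethylsilane | C#C[Si](C)(C)C | starting material
6 | [(6-bromo-2,2-dimethylchroman-8-yl)ethynyl]trimethylsilane | CC1(C)CCc2cc(Br)cc(C#C[Si](C)(C)C)c2O1 | intermediate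
7 | 6-bromo-8-ethynyl-2,2-dimethylchroman | CC1(C)CCc2cc(Br)cc(C#C)c2O1 | intermediate
8 | lithium (6-bromo-2,2-dimethylchroman-8-yl)acetylide | [Li+].[C-]#Cc1cc(Br)cc2CCC(C)(C)Oc12 | intermediate
9 | lithium 2-(6-bromo-2,2-dimethylchroman-8-yl)ethynolate | [Li+].[O-]C#Cc1cc(Br)cc2CCC(C)(C)Oc12 | intermediate
10 | 6-bromo-2,2-dimethyl-8-[(triisopropylsilyloxy)ethynyl]chroman | CC1(C)CCc2cc(Br)cc(C#CO[Si](C(C)C)(C(C)C)C(C)C)c2O1 | intermediate
11 | 3-ethoxycyclobut-2-en-1-one | CCOC1=CC(=O)C1 | starting material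
12 | 3-ethoxybuta-1,3-dien-1-one (3-ethoxyvinylketene) | C=C(OCC)C=C=O | intermediate
13 | 2-(6-bromo-2,2-dimethylchroman-8-yl)-4-(1-ethoxyethenyl)-3-(triisopropylsilyloxy)cyclobut-2-en-1-one (racemic) | CCOC(=C)C1C(=O)C(c2cc(Br)cc3CCC(C)(C)Oc23)=C1O[Si](C(C)C)(C(C)C)C(C)C | intermediate
14 | (3E)-2-(6-bromo-2,2-dimethylchroman-8-yl)-5-ethoxy-3-(triisopropylsilyloxy)hexa-1,3,5-trien-1-one (ketene carbon and ethoxyvinyl group cis) | O=C=C(c1cc(Br)cc2CCC(C)(C)Oc12)/C(O[Si](C(C)C)(C(C)C)C(C)C)=C\C(OCC)=C | intermediate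
15 | 2-(6-bromo-2,2-dimethylchroman-8-yl)-5-ethoxy-3-(triisopropylsilyloxy)cyclohexa-2,4-dien-1-one | CCOC1=CC(O[Si](C(C)C)(C(C)C)C(C)C)=C(c2cc(Br)cc3CCC(C)(C)Oc23)C(=O)C1 | intermediate
16 | 2-(6-bromo-2,2-dimethylchroman-8-yl)-5-ethoxy-3-(triisopropylsilyloxy)phenol | CCOc1cc(O)c(-c2cc(Br)cc3CCC(C)(C)Oc23)c(O[Si](C(C)C)(C(C)C)C(C)C)c1 | intermediate
17 | 2-(6-bromo-2,2-dimethylchroman-8-yl)-5-ethoxybenzene-1,3-diol | CCOc1cc(O)c(-c2cc(Br)cc3CCC(C)(C)Oc23)c(O)c1 | intermediate
18 | difluoroboron chelate of ketone 19 (boron bridging the 2-oxygen and the acetyl oxygen) | CCOc1cc(O)c(-c2cc(Br)cc3CCC(C)(C)Oc23)c2O[B-](F)(F)[O+]=C(C)c12 | intermediate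
19 | 1-[3-(6-bromo-2,2-dimethylchroman-8-yl)-6-ethoxy-2,4-dihydroxyphenyl]ethan-1-one | CCOc1cc(O)c(-c2cc(Br)cc3CCC(C)(C)Oc23)c(O)c1C(C)=O | intermediate
20 | 1-[4-(benzyloxy)-3-(6-bromo-2,2-dimethylchroman-8-yl)-6-ethoxy-2-hydroxyphenyl]ethan-1-one | CCOc1cc(OCc2ccccc2)c(-c2cc(Br)cc3CCC(C)(C)Oc23)c(O)c1C(C)=O | intermediate
21 | 4-(benzyloxy)benzaldehyde | O=Cc1ccc(OCc2ccccc2)cc1 | starting material
22 | (E)-1-[4-(benzyloxy)-3-(6-bromo-2,2-dimethylchroman-8-yl)-6-ethoxy-2-hydroxyphenyl]-3-[4-(benzyloxy)phenyl]prop-2-en-1-one | CCOc1cc(OCc2ccccc2)c(-c2cc(Br)cc3CCC(C)(C)Oc23)c(O)c1C(=O)/C=C/c1ccc(OCc2ccccc2)cc1 | intermediate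
23 | 7-(benzyloxy)-2-[4-(benzyloxy)phenyl]-8-(6-bromo-2,2-dimethylchroman-8-yl)-5-ethoxychroman-4-one (racemic) | CCOc1cc(OCc2ccccc2)c(-c2cc(Br)cc3CCC(C)(C)Oc23)c2OC(c3ccc(OCc4ccccc4)cc3)CC(=O)c12 | intermediate
24 | 7-(benzyloxy)-2-[4-(benzyloxy)phenyl]-8-(6-bromo-2,2-dimethylchroman-8-yl)-5-ethoxy-4H-chromen-4-one | CCOc1cc(OCc2ccccc2)c(-c2cc(Br)cc3CCC(C)(C)Oc23)c2oc(-c3ccc(OCc4ccccc4)cc3)cc(=O)c12 | intermediate
25 | methyl 8-{7-(benzyloxy)-2-[4-(benzyloxy)phenyl]-5-ethoxy-4-oxo-4H-chromen-8-yl}-2,2-dimethylchroman-6-carboxylate | CCOc1cc(OCc2ccccc2)c(-c2cc(C(=O)OC)cc3CCC(C)(C)Oc23)c2oc(-c3ccc(OCc4ccccc4)cc3)cc(=O)c12 | intermediate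
26 | 2′,4′,6′-trihydroxyacetophenone | CC(=O)c1c(O)cc(O)cc1O | starting material
27 | 1-[2,4-bis(benzyloxy)-6-hydroxyphenyl]ethan-1-one | CC(=O)c1c(O)cc(OCc2ccccc2)cc1OCc1ccccc1 | intermediate
28 | 1-[2,4-bis(benzyloxy)-6-hydroxyphenyl]-3-(8-{7-(benzyloxy)-2-[4-(benzyloxy)phenyl]-5-ethoxy-4-oxo-4H-chromen-8-yl}-2,2-dimethylchroman-6-yl)propane-1,3-dione | CCOc1cc(OCc2ccccc2)c(-c2cc(C(=O)CC(=O)c3c(O)cc(OCc4ccccc4)cc3OCc3ccccc3)cc3CCC(C)(C)Oc23)c2oc(-c3ccc(OCc4ccccc4)cc3)cc(=O)c12 | intermediate
29 | 5,7-bis(benzyloxy)-2-(8-{7-(benzyloxy)-2-[4-(benzyloxy)phenyl]-5-ethoxy-4-oxo-4H-chromen-8-yl}-2,2-dimethylchroman-6-yl)-4H-chromen-4-one | CCOc1cc(OCc2ccccc2)c(-c2cc(-c3cc(=O)c4c(OCc5ccccc5)cc(OCc5ccccc5)cc4o3)cc3CCC(C)(C)Oc23)c2oc(-c3ccc(OCc4ccccc4)cc3)cc(=O)c12 | intermediate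
30 | 8-[6-(5,7-dihydroxy-4-oxo-4H-chromen-2-yl)-2,2-dimethylchroman-8-yl]-5,7-dihydroxy-2-(4-hydroxyphenyl)-4H-chromen-4-one (CNP0127025.0) | CC1(C)CCc2cc(-c3cc(=O)c4c(O)cc(O)cc4o3)cc(-c3c(O)cc(O)c4c(=O)cc(-c5ccc(O)cc5)oc34)c2O1 | target

**Count and risks**

Total steps: 15. Longest linear sequence: 14 (steps 1–12, 14, 15); step 13 is a one-step side branch.

Steps most likely to fail:

1. Step 6. The push–pull cyclobutenone may open too slowly below the temperature at which the siloxyalkyne isomerizes to a silylketene, and the phenol formed may be acylated by unconsumed vinylketene, so conversion to the biaryl could stall. The fallback gives up the annulation and makes the biaryl bond by cross-coupling; it sets out from 4 and comes back at 17. Phloroglucinol is mono-etherified (EtOH, HCl) to 5-ethoxybenzene-1,3-diol F1 and protected (MOMCl, i-Pr2NEt, CH2Cl2) as 1-ethoxy-3,5-bis(methoxymethoxy)benzene F2. Directed lithiation between the two acetal oxygens (n-BuLi, THF, 0 °C) and borylation (B(OMe)3, then aq NH4Cl) give [4-ethoxy-2,6-bis(methoxymethoxy)phenyl]boronic acid F3. Suzuki–Miyaura coupling of F3 with 4 (Pd(OAc)2, SPhos, K3PO4, toluene/H2O, 60 °C), in which the C–I bond reacts before the C–Br bond, should give 6-bromo-8-[4-ethoxy-2,6-bis(methoxymethoxy)phenyl]-2,2-dimethylchroman F4. HCl in MeOH then removes both acetals to give 17.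

2. Step 5. Protonation or over-oxidation of the ynolate, silylation on carbon instead of oxygen, and hydrolysis of the ynol silyl ether on isolation could each erode the siloxyalkyne. The fallback reaches the ynolate from an electrophilic alkyne; it sets out from 7 and comes back at 9, which is silylated with TIPSOTf as in step 5 to give 10. Alkyne 7 and PhI(OH)OTs (CH2Cl2, rt) give [(6-bromo-2,2-dimethylchroman-8-yl)ethynyl](phenyl)iodonium 4-methylbenzenesulfonate F5. CuOTf (cat., MeCN) converts it, with loss of iodobenzene, into (6-bromo-2,2-dimethylchroman-8-yl)ethynyl 4-methylbenzenesulfonate F6. MeLi (THF, −78 °C) attacks sulfur and releases ynolate 9 without touching the aryl bromide.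

3. Step 15. The boron Lewis acid may ionize the tertiary C2–O bond of the chroman, may leave the chelated ethyl ether partly intact, and benzyl cations may alkylate the phloroglucinol rings. The fallback separates the two kinds of ether cleavage; it sets out from 29 and comes back at 30. Hydrogenolysis (H2, Pd/C, THF/MeOH, rt) removes the four benzyl groups to give 2-{8-[5-ethoxy-7-hydroxy-2-(4-hydroxyphenyl)-4-oxo-4H-chromen-8-yl]-2,2-dimethylchroman-6-yl}-5,7-dihydroxy-4H-chromen-4-one F7. MgI2·OEt2 (THF/toluene, 80 °C) then cleaves only the ethyl ether held in the magnesium chelate with the C4 carbonyl, a reagent mild enough for acid-sensitive ethers, to give 30.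

**Further compounds**

F1 | step 6 | 5-ethoxybenzene-1,3-diol | CCOc1cc(O)cc(O)c1
F2 | step 6 | 1-ethoxy-3,5-bis(methoxymethoxy)benzene | CCOc1cc(OCOC)cc(OCOC)c1
F3 | step 6 | [4-ethoxy-2,6-bis(methoxymethoxy)phenyl]boronic acid | CCOc1cc(OCOC)c(B(O)O)c(OCOC)c1
F4 | step 6 | 6-bromo-8-[4-ethoxy-2,6-bis(methoxymethoxy)phenyl]-2,2-dimethylchroman | CCOc1cc(OCOC)c(-c2cc(Br)cc3CCC(C)(C)Oc23)c(OCOC)c1
F5 | step 5 | [(6-bromo-2,2-dimethylchroman-8-yl)ethynyl](phenyl)iodonium 4-methylbenzenesulfonate | CC1(C)CCc2cc(Br)cc(C#C[I+]c3ccccc3)c2O1.Cc1ccc(S(=O)(=O)[O-])cc1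
F6 | step 5 | (6-bromo-2,2-dimethylchroman-8-yl)ethynyl 4-methylbenzenesulfonate | Cc1ccc(S(=O)(=O)OC#Cc2cc(Br)cc3CCC(C)(C)Oc23)cc1
F7 | step 15 | 2-{8-[5-ethoxy-7-hydroxy-2-(4-hydroxyphenyl)-4-oxo-4H-chromen-8-yl]-2,2-dimethylchroman-6-yl}-5,7-dihydroxy-4H-chromen-4-one | CCOc1cc(O)c(-c2cc(-c3cc(=O)c4c(O)cc(O)cc4o3)cc3CCC(C)(C)Oc23)c2oc(-c3ccc(O)cc3)cc(=O)c12
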